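The B-ring 2,2-dimethylpyran (O on C4', carbon on C3') is closed last, on a finished pyrano-coumaronochromone. Its precursor 19 carries a 1,1-dimethylpropargyl ether on O4' and a formyl group on C5'. The formyl group masks the 5'-hydroxyl and leaves C3' as the only free carbon ortho to O4'. One heating runs the propargyl Claisen shift, 1,5-hydrogen shift and oxa-6π electrocyclization that build the pyran ring. The same heating moves a 1,1-dimethylallyl group from O5 to C6 of ring A by a second [3,3] shift, which frees the chelated 5-OH. A Dakin oxidation then turns the formyl group into the 5'-OH.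

Key step: step 12

Remark: the fused compounds keep isoflavone locants (C2 to C4, ring A C5 to C8, ring B C1' to C6'); in the coumaronochromones the furan oxygen joins C2 and C2'.

Step 1
Reactants: 1 2,4,6-trihydroxyacetophenone; 2 3-chloro-3-methylbut-1-yne
Product: 3 1-{2,6-dihydroxy-4-[(2-methylbut-3-yn-2-yl)oxy]phenyl}ethanone
Conditions: 2 (1.1 equiv), K2CO3, KI, CuI (cat.), acetone, 55 °C
Reagents that add atoms: 3-chloro-3-methylbut-1-yne (2), C#CC(C)(C)Cl
Why: Copper-assisted O-alkylation of a phenol with a tertiary propargyl chloride should take the 4-OH, which is para to the acetyl group, not chelated and the most acidic of the three.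

Step 2
Reactants: 3 para propargyl ether
Product: 4 1-(5,7-dihydroxy-2,2-dimethyl-2H-chromen-6-yl)ethanone
Conditions: o-xylene, 140 °C
Reagents that add atoms: none
Why: Thermal propargyl Claisen rearrangement, 1,5-hydrogen shift and oxa-6π electrocyclization; the two ortho carbons are equivalent and the ring can only close on the former ether oxygen, so a single chromene should form.

Step 3
Reactants: 4 chromene diol; 2 3-chloro-3-methylbut-1-yne
Product: 5 1-{5-hydroxy-2,2-dimethyl-7-[(2-methylbut-3-yn-2-yl)oxy]-2H-chromen-6-yl}ethanone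
Conditions: 2 (1.2 equiv), K2CO3, KI, CuI (cat.), acetone, 50 °C
Reagents that add atoms: 3-chloro-3-methylbut-1-yne (2), C#CC(C)(C)Cl
Why: Copper-assisted phenol O-propargylation with the bulky tertiary electrophile should take the 7-OH, because the 5-OH is crowded by the peri C4–H of the pyran ring and held in the stronger hydrogen bond to the acetyl group.

Step 4
Reactants: 5 mono ether; 6 N,N-dimethylformamide dimethyl acetal; 7 iodine
Product: 9 3-iodo-8,8-dimethyl-5-[(2-methylbut-3-yn-2-yl)oxy]-4H,8H-pyrano[2,3-f]chromen-4-one, via enaminone 8 (not isolated)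
Conditions: 6 (3 equiv), toluene, 90 °C; then 7 (1.2 equiv), CHCl3, rt
Reagents that add atoms: N,N-dimethylformamide dimethyl acetal (6), COC(OC)N(C)C; iodine (7), II
Why: Enaminone formation and iodine-induced cyclization (Gammill 3-iodochromone synthesis); the 5-OH is the only free phenol, so the pyranone must close on it and the angular pyranochromone results.

Step 5
Reactants: 10 5-bromo-2,4-dihydroxybenzaldehyde; 11 chloromethyl methyl ether
Product: 12 5-bromo-2,4-bis(methoxymethoxy)benzaldehyde
Conditions: 11 (2.5 equiv), K2CO3, acetone, reflux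
Reagents that add atoms: chloromethyl methyl ether (11), COCCl
Why: Williamson-type MOM protection of both phenols, which keeps them inert during borylation and cross-coupling.

Step 6
Reactants: 12 aryl bromide; 13 bis(pinacolato)diboron
Product: 14 2,4-bis(methoxymethoxy)-5-(4,4,5,5-tetramethyl-1,3,2-dioxaborolan-2-yl)benzaldehyde
Conditions: 13 (1.2 equiv), Pd(dppf)Cl2 (3 mol %), KOAc, 1,4-dioxane, 90 °C
Reagents that add atoms: bis(pinacolato)diboron (13), CC1(C)OB(OC1(C)C)B1OC(C)(C)C(C)(C)O1
Why: Miyaura borylation of an aryl bromide; the aldehyde and the MOM ethers tolerate the weak acetate base.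

Step 7
Reactants: 9 3-iodochromone; 14 arylboronate
Product: 15 5-{8,8-dimethyl-5-[(2-methylbut-3-yn-2-yl)oxy]-4-oxo-4H,8H-pyrano[2,3-f]chromen-3-yl}-2,4-bis(methoxymethoxy)benzaldehyde
Conditions: Pd(PPh3)4 (5 mol %), K2CO3, DME–H2O, 80 °C
Reagents that add atoms: arylboronate 14, COCOc1cc(OCOC)c(C=O)cc1B1OC(C)(C)C(C)(C)O1
Why: Suzuki–Miyaura coupling of the 3-iodochromone with the arylboronate; copper-free carbonate conditions should leave the hindered terminal alkyne untouched.

Step 8
Reactants: 15 bis-MOM isoflavone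
Product: 16 5-{8,8-dimethyl-5-[(2-methylbut-3-yn-2-yl)oxy]-4-oxo-4H,8H-pyrano[2,3-f]chromen-3-yl}-2,4-dihydroxybenzaldehyde
Conditions: HCl (3 M aq.), MeOH–THF, 50 °C
Reagents that add atoms: none
Why: Acid-catalysed acetal cleavage of both MOM ethers; the chromene and the tertiary propargyl aryl ether should survive dilute acid because the propargylic cation is poorly stabilized.

Step 9
Reactants: 16 2'-hydroxyisoflavone
Product: 17 coumaronochromone with 7,8-fused 2,2-dimethyl-2H-pyran (O on C7) bearing 5-O-(2-methylbut-3-yn-2-yl) 4'-OH 5'-CHO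
Conditions: DDQ (1.2 equiv), 1,4-dioxane, rt to 60 °C
Reagents that add atoms: none
Why: DDQ-mediated dehydrogenative cyclization of a 2'-hydroxyisoflavone (oxa-Michael addition of the 2'-OH to C2, then dehydrogenation across C2–C3); the formyl group makes ring B electron-poorer and should protect it from over-oxidation.

Step 10
Reactants: 17 alkyne
Product: 18 coumaronochromone as 17 but with 5-O-(2-methylbut-3-en-2-yl)
Conditions: H2 (1 atm), Lindlar catalyst (Pd/CaCO3 poisoned with Pb(OAc)2), quinoline, EtOAc, rt
Reagents that add atoms: none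
Why: Lindlar semi-hydrogenation of the terminal alkyne to the 1,1-dimethylallyl ether; the poisoned catalyst should not reduce the chromene double bond or the aldehyde.

Step 11
Reactants: 18 phenol aldehyde; 2 3-chloro-3-methylbut-1-yne
Product: 19 coumaronochromone as 18 but with 4'-O-(2-methylbut-3-yn-2-yl)
Conditions: 2 (1.5 equiv), K2CO3, KI, CuI (cat.), acetone, 45 °C
Reagents that add atoms: 3-chloro-3-methylbut-1-yne (2), C#CC(C)(C)Cl
Why: Copper-assisted O-propargylation of the only free phenol (4'-OH), run below 50 °C so that the allyl ether on O5 does not rearrange yet.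

Step 12
Reactants: 19 allyl ether / propargyl ether
Product: 22 5-hydroxy-6-(3-methylbut-2-enyl) coumaronochromone with 2,2-dimethyl-2H-pyrans fused at C7–C8 and C3'–C4' and a 5'-CHO group, via C6-prenyl phenol 20 (not isolated), via o-quinone methide 21 (not isolated)
Conditions: N,N-diethylaniline, argon, 110 °C (1 h), then 175 °C
Reagents that add atoms: none
Why: At 110 °C the 1,1-dimethylallyl ether undergoes an aromatic Claisen [3,3] shift from O5 to C6 (20); at 175 °C the propargyl ether shifts [3,3] from O4' to C3', the allenyl dienone enolizes, a 1,5-hydrogen shift gives the vinyl o-quinone methide 21, and this closes to the 2H-pyran. The closest known reactions are the thermal conversion of aryl 1,1-dimethylpropargyl ethers into 2,2-dimethyl-2H-chromenes and the Claisen rearrangement of aryl 1,1-dimethylallyl ethers to ortho-prenylphenols. The pyran ring closes by a thermal disrotatory oxa-6π electrocyclization that forms the O4'–CMe2 bond, after the sigmatropic shift has made the bond from C3'. No stereocenter is formed. The step needs ortho-regioselectivity twice: on ring B only C3' is open because C5' bears the formyl group, and on ring A only C6 is open because C4a is a ring-fusion carbon. The lower activation temperature of the allyl shift should let the prenyl group settle on C6 before ring B reacts.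

Step 13
Reactants: 22 aldehyde; 23 hydrogen peroxide
Product: 25 CNP0323631.0, via aryl formate 24 (not isolated)
Conditions: 23 (30 % aq., 2 equiv), KHSO4 (cat.), MeOH–CH2Cl2, rt
Reagents that add atoms: hydrogen peroxide (23), OO
Why: Dakin-type oxidation (acid-catalysed Baeyer–Villiger aryl migration of an aldehyde that has an alkoxy group ortho and an aryloxy group para) followed by methanolysis of the formate; with no peracid present the three alkenes should not be epoxidized.

Compound list
1 | 2,4,6-trihydroxyacetophenone | CC(=O)c1c(O)cc(O)cc1O | starting material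
2 | 3-chloro-3-methylbut-1-yne | C#CC(C)(C)Cl | starting material
3 | 1-{2,6-dihydroxy-4-[(2-methylbut-3-yn-2-yl)oxy]phenyl}ethanone | CC(=O)c1c(O)cc(OC(C)(C)C#C)cc1O | intermediate
4 | 1-(5,7-dihydroxy-2,2-dimethyl-2H-chromen-6-yl)ethanone | CC(=O)c1c(O)cc2OC(C)(C)C=Cc2c1O | intermediate
5 | 1-{5-hydroxy-2,2-dimethyl-7-[(2-methylbut-3-yn-2-yl)oxy]-2H-chromen-6-yl}ethanone | CC(=O)c1c(OC(C)(C)C#C)cc2OC(C)(C)C=Cc2c1O | intermediate
6 | N,N-dimethylformamide dimethyl acetal | COC(OC)N(C)C | starting material
7 | iodine | II | starting material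
8 | (E)-3-(dimethylamino)-1-{5-hydroxy-2,2-dimethyl-7-[(2-methylbut-3-yn-2-yl)oxy]-2H-chromen-6-yl}prop-2-en-1-one | CN(C)/C=C/C(=O)c1c(OC(C)(C)C#C)cc2OC(C)(C)C=Cc2c1O | intermediate
9 | 3-iodo-8,8-dimethyl-5-[(2-methylbut-3-yn-2-yl)oxy]-4H,8H-pyrano[2,3-f]chromen-4-one | O=c1c(I)coc2c3C=CC(C)(C)Oc3cc(OC(C)(C)C#C)c12 | intermediate
10 | 5-bromo-2,4-dihydroxybenzaldehyde | O=Cc1cc(Br)c(O)cc1O | starting material
11 | chloromethyl methyl ether | COCCl | starting material
12 | 5-bromo-2,4-bis(methoxymethoxy)benzaldehyde | COCOc1cc(OCOC)c(C=O)cc1Br | intermediate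
13 | bis(pinacolato)diboron | CC1(C)OB(OC1(C)C)B1OC(C)(C)C(C)(C)O1 | starting material
14 | 2,4-bis(methoxymethoxy)-5-(4,4,5,5-tetramethyl-1,3,2-dioxaborolan-2-yl)benzaldehyde | COCOc1cc(OCOC)c(C=O)cc1B1OC(C)(C)C(C)(C)O1 | intermediate
15 | 5-{8,8-dimethyl-5-[(2-methylbut-3-yn-2-yl)oxy]-4-oxo-4H,8H-pyrano[2,3-f]chromen-3-yl}-2,4-bis(methoxymethoxy)benzaldehyde | COCOc1cc(OCOC)c(C=O)cc1-c1coc2c3C=CC(C)(C)Oc3cc(OC(C)(C)C#C)c2c1=O | intermediate
16 | 5-{8,8-dimethyl-5-[(2-methylbut-3-yn-2-yl)oxy]-4-oxo-4H,8H-pyrano[2,3-f]chromen-3-yl}-2,4-dihydroxybenzaldehyde | O=Cc1cc(-c2coc3c4C=CC(C)(C)Oc4cc(OC(C)(C)C#C)c3c2=O)c(O)cc1O | intermediate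
17 | coumaronochromone with 7,8-fused 2,2-dimethyl-2H-pyran (O on C7), 5-O-(2-methylbut-3-yn-2-yl), 4'-OH, 5'-CHO | O=Cc1cc2c(cc1O)oc1oc3c4C=CC(C)(C)Oc4cc(OC(C)(C)C#C)c3c(=O)c12 | intermediate
18 | as 17, with 5-O-(2-methylbut-3-en-2-yl) in place of the alkynyl ether | O=Cc1cc2c(cc1O)oc1oc3c4C=CC(C)(C)Oc4cc(OC(C)(C)C=C)c3c(=O)c12 | intermediate
19 | as 18, with 4'-O-(2-methylbut-3-yn-2-yl) in place of 4'-OH | O=Cc1cc2c(cc1OC(C)(C)C#C)oc1oc3c4C=CC(C)(C)Oc4cc(OC(C)(C)C=C)c3c(=O)c12 | intermediate
20 | as 19, with 5-OH and 6-(3-methylbut-2-enyl) in place of the O5 allyl ether | O=Cc1cc2c(cc1OC(C)(C)C#C)oc1oc3c4C=CC(C)(C)Oc4c(CC=C(C)C)c(O)c3c(=O)c12 | intermediate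
21 | o-quinone methide of 20: ring B as 4'-oxo-3'-(3-methylbut-2-enylidene) cyclohexadienone, 5'-CHO | O=CC1=CC2=C(OC3=C2C(=O)c2c(O)c(CC=C(C)C)c4OC(C)(C)C=Cc4c2O3)C(=CC=C(C)C)C1=O | intermediate
22 | 5-hydroxy-6-(3-methylbut-2-enyl) coumaronochromone with 2,2-dimethyl-2H-pyrans fused at C7–C8 (O on C7) and C3'–C4' (O on C4'), 5'-CHO | CC(C)=CCc1c2c(c3oc4oc5c6c(c(C=O)cc5c4c(=O)c3c1O)OC(C)(C)C=C6)C=CC(C)(C)O2 | intermediate
23 | hydrogen peroxide | OO | starting material
24 | 5'-O-formate of 25 | CC(C)=CCc1c2c(c3oc4oc5c6c(c(OC=O)cc5c4c(=O)c3c1O)OC(C)(C)C=C6)C=CC(C)(C)O2 | intermediate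
25 | CNP0323631.0: 5,5'-dihydroxy-6-(3-methylbut-2-enyl) coumaronochromone with 2,2-dimethyl-2H-pyrans fused at C7–C8 (O on C7) and C3'–C4' (O on C4') | CC(C)=CCc1c2c(c3oc4oc5c6c(c(O)cc5c4c(=O)c3c1O)OC(C)(C)C=C6)C=CC(C)(C)O2 | target

Total step count: 13. Longest linear sequence: 11 steps (steps 1 to 4 and 7 to 13); steps 5 and 6 make the ring B fragment.

Steps most likely to fail

Step 13. The peroxide may attack the electron-rich chromene or prenyl double bonds, or the acid may cyclize the prenyl group onto the 5-OH, before aryl migration is complete. The fallback sets out from 18 and comes back at 25. It unmasks the phenol while a free ortho hydroxyl is still present. Classical Dakin oxidation of 18 (H2O2, NaOH, THF–H2O, 0 °C) should give the aryl formate F1, hydrolysed in the flask to the catechol F2. Heating in toluene at 110 °C should shift the allyl group from O5 to C6 to give the prenylated catechol F3. Condensation of F3 with 3-methylbut-2-enal (ethylenediammonium diacetate, xylene, 120 °C; Knoevenagel condensation and oxa-6π electrocyclization) should then give 25. This fallback is less secure in regiochemistry: it relies on C3' being preferred over C6', which lies in the bay next to the C4 carbonyl.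

Step 12. At 175 °C the tertiary allyl group may be lost as isoprene, or the material may decompose before the slower propargyl shift next to the formyl group is finished. The fallback sets out from 18 and comes back at 22, and it separates the two events. Heating 18 alone (toluene, 110 °C) should give the C6-prenyl phenol aldehyde F4. O-propargylation with 2 (K2CO3, KI, CuI, acetone, 45 °C) should take the 4'-OH and not the chelated, hindered 5-OH, and give 20. A gold-catalysed 6-endo hydroarylation of the aryl propargyl ether (Ph3PAuNTf2, 2 mol %, CH2Cl2, rt) should then close the pyran at C3' to give 22 without strong heating.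

Step 3. Alkylation may fall on O5 instead of O7, or on both hydroxyls. The fallback sets out from 1 and comes back at 5, and it fixes the ether before the pyran is made. Para-selective protection of 1 (11, 1 equiv, iPr2NEt, CH2Cl2, 0 °C) should give the 4-O-MOM ether F5. O-propargylation of one of its two equivalent hydroxyls with 2 should give the propargyl ether F6. Acid cleavage of the MOM group (HCl, MeOH, 40 °C) should give the 2,4-diol F7. Chromenylation with 3-methylbut-2-enal (ethylenediammonium diacetate, toluene, 100 °C) should occur at the carbon between the two free hydroxyls and close on the unchelated 4-oxygen, giving 5.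

Further compounds
F1 | step 13 | 5'-O-formate of the catechol F2 (Dakin intermediate from 18) | O=COc1cc2c(cc1O)oc1oc3c4C=CC(C)(C)Oc4cc(OC(C)(C)C=C)c3c(=O)c12
F2 | step 13 | coumaronochromone with 7,8-fused 2,2-dimethyl-2H-pyran, 5-O-(2-methylbut-3-en-2-yl), 4',5'-dihydroxy | Oc1cc2c(cc1O)oc1oc3c4C=CC(C)(C)Oc4cc(OC(C)(C)C=C)c3c(=O)c12
F3 | step 13 | 5,4',5'-trihydroxy-6-(3-methylbut-2-enyl) coumaronochromone with 7,8-fused 2,2-dimethyl-2H-pyran | CC(C)=CCc1c2c(c3oc4oc5cc(O)c(O)cc5c4c(=O)c3c1O)C=CC(C)(C)O2
F4 | step 12 | 5,4'-dihydroxy-6-(3-methylbut-2-enyl)-5'-formyl coumaronochromone with 7,8-fused 2,2-dimethyl-2H-pyran | O=Cc1cc2c(cc1O)oc1oc3c4C=CC(C)(C)Oc4c(CC=C(C)C)c(O)c3c(=O)c12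
F5 | step 3 | 1-[2,6-dihydroxy-4-(methoxymethoxy)phenyl]ethanone | CC(=O)c1c(O)cc(OCOC)cc1O
F6 | step 3 | 1-{2-hydroxy-4-(methoxymethoxy)-6-[(2-methylbut-3-yn-2-yl)oxy]phenyl}ethanone | CC(=O)c1c(O)cc(OCOC)cc1OC(C)(C)C#C
F7 | step 3 | 1-{2,4-dihydroxy-6-[(2-methylbut-3-yn-2-yl)oxy]phenyl}ethanone | CC(=O)c1c(O)cc(O)cc1OC(C)(C)C#C
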